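Compare the earlier runs at 40.0 min: south-east holds more target than north-west, 22.3% against 15.0%, but its solid electrophile stands close, 62.4% against 64.9%.

| setting | north-west | south-east | grey | amber |
|---|---|---|---|---|
| solid electrophile | 0.078 M | 0.078 M | 0.078 M | 0.078 M |
| protonated nucleophile | 0.13 M | 0.29 M | 0.200 M | 0.100 M |
| gas | 10 mM (held) | 10 mM (held) | 10 mM (held) | 10 mM (held) |
| remark | run made earlier | run made earlier |  |  |
| time |  |  | 80 min | 80 min |

- north-west (time / min: solid electrophile / %, target / %): 6.00: 93.3, 0.3; 12.0: 87.7, 2.3; 20.0: 81.0, 4.5; 25.0: 76.7, 7.1; 30.0: 72.7, 8.2; 40.0: 64.9, 15.0
- south-east (time / min: solid electrophile / %, target / %): 6.00: 94.0, 0.3; 12.0: 87.4, 1.1; 20.0: 79.9, 5.0; 25.0: 76.4, 8.5; 30.0: 72.5, 13.4; 40.0: 62.4, 22.3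

(readings scatter by 0.5 percentage points)

1. part of the solid electrophile that has reacted (what has only dissolved counts as not reacted) at the end, grey
2. part of the solid electrophile that has reacted (what has only dissolved counts as not reacted) at the end, amber
3. what raising the concentration of protonated nucleophile from its lowest to its highest value here does to the part of the solid electrophile that has reacted (what has only dissolved counts as not reacted) (changes below 5 percentage points count as none) (it rises / it falls / no change)

- solid, in amounts per volume of the solution: solid electrophile
- at the start none of free base is dissolved
- the earlier runs were read with a standard deviation of 0.5 percentage points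
- candidate steps: solid electrophile <-> electrophile; nucleophile + acid set free <-> protonated nucleophile; acid set free + free base <-> salt of the base; electrophile + nucleophile -> acid set free + target; gas <-> free base
- at the start none of the solid electrophile is in solution
- what has only dissolved of solid electrophile counts as not reacted

So treat the flask as a first-order lag: solid feeds dissolved electrophile at a steady rate, taken from the mean loss of 36.4% in 40.0 min, and nucleophile drains it. Assume free base frees the nucleophile charged. Then divide the target slope from 20.0 min to 40.0 min by dissolved electrophile (neither solid nor target) and by that charge, and average the runs: the drain constant k, target made per dissolved electrophile and per nucleophile, reads 0.215 L mol⁻¹ min⁻¹.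

The pseudo-first-order time constant is τ = 1/(k c_N), with c_N the nucleophile concentration, and target equals feed times (t − τ f), with f the filled fraction of the lag at time t. For amber, c_N at its charge gives τ = 46.5 min and target 38.0%. But each target uses one nucleophile, so go round again with the charge less half of that target: c_N = 0.0852 M, τ = 54.6 min, target 34.5%. Grey goes from 52.2% to 50.2%.

The forecast gives 52% for grey, 44% for amber, and it rises: “Higher concentration therefore raises conversion.” My amber figure stands lower.

The flask gives 47.4% in grey and 31.4% in amber, and it rises by 16 percentage points; the forecast stands 13 points high in amber.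

    solid electrophile ⇌ electrophile, rate k1*(cs1 - [electrophile]) while solid is left; crystals form when [electrophile] > cs1 (solubility = 45.0 mM, k = 0.0200 min⁻¹)
    nucleophile + acid set free ⇌ protonated nucleophile, settled at all times (K = 4800 L mol⁻¹)
    acid set free + free base ⇌ salt of the base, settled at all times (K = 2.20 × 10⁶ L mol⁻¹)
    electrophile + nucleophile → acid set free + target (k = 0.230 L mol⁻¹ min⁻¹)
    gas ⇌ free base, rate k5*(csat - [free base]) (kL = 1.10 min⁻¹)

In grey, electrophile is made 3.42 times faster than used at 10.9 min, but 1.07 times at 80.0 min. Amber, with 0.0735 M of nucleophile against 0.155 M in grey at 80.0 min, holds more electrophile than grey then, 28.6% against 19.9%.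

Carry k to a neighbour of grey charged with 0.019 M of solid electrophile. The same feed in M dissolves it in 26.8 min, τ is 24.4 min, and decay from mid-feed to 80 min gives 93.5% reacted; the flask gives 93.1%.

All runs were generated by integration from invented constants, and the scatter is random.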